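**Retrosynthetic overview**

1. Last bond: Wittig at C11'=C12' between a C25 polyenyl phosphonium salt (β half, 3-myristate) and an ε-ring C15 dienal (3'-palmitate).
2. C25 salt: Wittig at C11=C12 of a β-ring C15 phosphonium salt with the C10 trienedial, then CHO → CH2OH → CH2PPh3Br.
3. β-ring C15 salt: C6–C7 by Stille coupling of a ring enol triflate with a C5 dienylstannane; the ring is bought as an enedione (enzymatic C=C reduction, ketone hydrogenation, myristoylation).
4. ε-ring C15 dienal: C7'=C8' by Horner–Wadsworth–Emmons olefination of the ring aldehyde; the ε ring itself is closed by Michael addition then intramolecular aldol condensation of a β-keto ester with an enone; Luche reduction and lipase resolution set C3' and C6'.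
5. Ring order: the ε ring is the only ring built and is closed in the first step; the β ring is carried intact from its starting material.

Assumption: racemates are written as a 1:1 pair of enantiomer SMILES, and commercial E/Z-mixed reagents are drawn as their E isomers.

**Route**

Step 1
Reactants: 1 mesityl oxide (4-methylpent-3-en-2-one); 2 ethyl acetoacetate (ethyl 3-oxobutanoate)
Product: 5 ethyl 2,6,6-trimethyl-4-oxocyclohex-2-ene-1-carboxylate (racemic), via Michael adduct 3 (not isolated), via ketol 4 (not isolated)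
Conditions: ZnCl2 (0.3 equiv), heptane–toluene, reflux, Dean–Stark water removal
Reagents that add atoms: none
Why: ZnCl2-promoted Michael addition of the acetoacetate enol to the enone gives 1,5-diketone 3, whose methyl-ketone enol closes the six-membered ε ring by intramolecular aldol addition onto the acetyl carbonyl (ketol 4) and dehydrates to the conjugated enone, a Robinson-type annulation that forms the one stereocentre as a racemate.

Step 2
Reactants: 5 ethyl 2,6,6-trimethyl-4-oxocyclohex-2-ene-1-carboxylate (racemic)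
Product: 6 ethyl (1RS,4RS)-4-hydroxy-2,6,6-trimethylcyclohex-2-ene-1-carboxylate (racemic; OH trans to the ester)
Conditions: NaBH4, CeCl3·7H2O, MeOH, −20 → 0 °C; silica chromatography
Reagents that add atoms: none
Why: Luche reduction gives clean 1,2-reduction of the enone without touching the ester, with hydride expected to enter anti to the pseudoaxial C6 methyl (syn to the pseudoaxial ester) so that the 1,4-trans alcohol predominates and the minor cis isomer is removed on silica.

Step 3
Reactants: 6 ethyl (1RS,4RS)-4-hydroxy-2,6,6-trimethylcyclohex-2-ene-1-carboxylate (racemic)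
Product: 7 ethyl (1R,4R)-4-hydroxy-2,6,6-trimethylcyclohex-2-ene-1-carboxylate (the unreacted enantiomer)
Conditions: lipase PS (Burkholderia cepacia), vinyl acetate, t-BuOMe, 30 °C, to about 55% conversion; silica chromatography
Reagents that add atoms: none
Why: Lipase-catalysed kinetic resolution by irreversible transesterification: following the Kazlauskas rule with the CH2–CMe2 flank as the large group the enzyme acetylates the (1S,4S)-alcohol, so that beyond half conversion the (1R,4R)-enantiomer remains in high ee, which fixes both ε-ring stereocentres (C3' and C6' of the target).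

Step 4
Reactants: 7 ethyl (1R,4R)-4-hydroxy-2,6,6-trimethylcyclohex-2-ene-1-carboxylate
Product: 8 ethyl (1R,4R)-4-[(tert-butyldimethylsilyl)oxy]-2,6,6-trimethylcyclohex-2-ene-1-carboxylate
Conditions: TBSCl, imidazole, DMF, rt
Reagents that add atoms: tert-butyldimethylsilyl chloride, CC(C)(C)[Si](C)(C)Cl
Why: Routine silyl ether protection of the secondary allylic alcohol, needed to survive the hydride, oxidation and olefination steps, with no stereocentre involved.

Step 5
Reactants: 8 ethyl (1R,4R)-4-[(tert-butyldimethylsilyl)oxy]-2,6,6-trimethylcyclohex-2-ene-1-carboxylate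
Product: 9 [(1R,4R)-4-[(tert-butyldimethylsilyl)oxy]-2,6,6-trimethylcyclohex-2-en-1-yl]methanol
Conditions: LiAlH4, Et2O, 0 °C; aq NaOH work-up
Reagents that add atoms: none
Why: LiAlH4 ester reduction delivers the primary alcohol while the silyl ether and the trisubstituted alkene are inert and no epimerisable centre is exposed to base.

Step 6
Reactants: 9 [(1R,4R)-4-[(tert-butyldimethylsilyl)oxy]-2,6,6-trimethylcyclohex-2-en-1-yl]methanol
Product: 10 (1R,4R)-4-[(tert-butyldimethylsilyl)oxy]-2,6,6-trimethylcyclohex-2-ene-1-carbaldehyde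
Conditions: Dess–Martin periodinane, NaHCO3, CH2Cl2, 0 °C → rt; used at once
Reagents that add atoms: none
Why: Dess–Martin oxidation runs under buffered, essentially neutral conditions, so the β,γ-unsaturated aldehyde forms without epimerisation at C1 or migration of the ring double bond into conjugation.

Step 7
Reactants: 10 (1R,4R)-4-[(tert-butyldimethylsilyl)oxy]-2,6,6-trimethylcyclohex-2-ene-1-carbaldehyde; 11 triethyl (2E)-3-methyl-4-phosphonobut-2-enoate
Product: 13 ethyl (2E,4E)-5-[(1R,4R)-4-[(tert-butyldimethylsilyl)oxy]-2,6,6-trimethylcyclohex-2-en-1-yl]-3-methylpenta-2,4-dienoate, via lithiated phosphonate 12 (not isolated)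
Conditions: LiN(SiMe3)2, THF–DMPU, −78 °C; then 10, −78 → 0 °C
Reagents that add atoms: none
Why: Horner–Wadsworth–Emmons olefination: the delocalised, weakly basic phosphonate anion adds through its α-carbon to the aldehyde at low temperature faster than it enolises it, giving the new disubstituted C=C bond E and mainly the 2E ester (the minor 2Z isomer is separated), with the ring stereocentres untouched.

Step 8
Reactants: 13 ethyl (2E,4E)-5-[(1R,4R)-4-[(tert-butyldimethylsilyl)oxy]-2,6,6-trimethylcyclohex-2-en-1-yl]-3-methylpenta-2,4-dienoate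
Product: 14 (2E,4E)-5-[(1R,4R)-4-[(tert-butyldimethylsilyl)oxy]-2,6,6-trimethylcyclohex-2-en-1-yl]-3-methylpenta-2,4-dien-1-ol
Conditions: i-Bu2AlH (2.5 equiv), CH2Cl2, −78 °C; aq potassium sodium tartrate work-up
Reagents that add atoms: none
Why: i-Bu2AlH reduces the conjugated ester by two 1,2-hydride additions to the allylic alcohol without conjugate reduction and leaves the silyl ether and the alkene geometry intact.

Step 9
Reactants: 14 (2E,4E)-5-[(1R,4R)-4-[(tert-butyldimethylsilyl)oxy]-2,6,6-trimethylcyclohex-2-en-1-yl]-3-methylpenta-2,4-dien-1-ol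
Product: 15 (2E,4E)-5-[(1R,4R)-4-[(tert-butyldimethylsilyl)oxy]-2,6,6-trimethylcyclohex-2-en-1-yl]-3-methylpenta-2,4-dienal
Conditions: MnO2 (activated, 15 equiv), CH2Cl2, rt
Reagents that add atoms: none
Why: MnO2 oxidises only allylic alcohols, so the dienol gives the dienal without over-oxidation or E/Z scrambling while the silyl-protected ring carbinol is inert.

Step 10
Reactants: 15 (2E,4E)-5-[(1R,4R)-4-[(tert-butyldimethylsilyl)oxy]-2,6,6-trimethylcyclohex-2-en-1-yl]-3-methylpenta-2,4-dienal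
Product: 16 (2E,4E)-5-[(1R,4R)-4-hydroxy-2,6,6-trimethylcyclohex-2-en-1-yl]-3-methylpenta-2,4-dienal
Conditions: Bu4NF, AcOH (1:1), THF, 0 °C → rt
Reagents that add atoms: none
Why: Fluoride-driven desilylation (strong Si–F bond) buffered with acetic acid removes the silyl group without aldol or elimination chemistry at the dienal and without ionising the allylic alcohol.

Step 11
Reactants: 16 (2E,4E)-5-[(1R,4R)-4-hydroxy-2,6,6-trimethylcyclohex-2-en-1-yl]-3-methylpenta-2,4-dienal; 17 palmitoyl chloride (hexadecanoyl chloride)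
Product: 18 (1R,4R)-3,5,5-trimethyl-4-[(1E,3E)-3-methyl-5-oxopenta-1,3-dien-1-yl]cyclohex-2-en-1-yl hexadecanoate
Conditions: pyridine, DMAP (cat.), CH2Cl2, 0 °C → rt
Reagents that add atoms: none
Why: DMAP-catalysed acylation (acyl-pyridinium transfer) esterifies the secondary alcohol with retention of configuration, and the dienal is unaffected.

Step 12
Reactants: 19 ketoisophorone (2,6,6-trimethylcyclohex-2-ene-1,4-dione)
Product: 20 (6R)-2,2,6-trimethylcyclohexane-1,4-dione
Conditions: ene-reductase OYE2, NADP+ (cat.), glucose dehydrogenase, D-glucose, phosphate buffer pH 7, 30 °C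
Reagents that add atoms: none
Why: Ene-reductase (old yellow enzyme) catalysed asymmetric conjugate reduction, the transformation baker's yeast performs on this enedione, adds hydride and a proton trans across the activated C=C and sets the methyl-bearing centre as R.

Step 13
Reactants: 20 (6R)-2,2,6-trimethylcyclohexane-1,4-dione
Product: 21 (4R,6R)-4-hydroxy-2,2,6-trimethylcyclohexan-1-one
Conditions: H2 (10 bar), Raney Ni, MeOH, rt; recrystallise
Reagents that add atoms: none
Why: Catalytic hydrogenation reduces only the unhindered C4 ketone (C1 is flanked by a quaternary and a tertiary carbon) from the equatorial face, away from the axial C2 methyl group, so this substrate-controlled reduction gives the axial 4R alcohol trans to the 6-methyl group, and crystallisation removes the minor 4S epimer.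

Step 14
Reactants: 21 (4R,6R)-4-hydroxy-2,2,6-trimethylcyclohexan-1-one; 22 myristoyl chloride (tetradecanoyl chloride)
Product: 23 (1R,5R)-3,3,5-trimethyl-4-oxocyclohexyl tetradecanoate
Conditions: pyridine, DMAP (cat.), CH2Cl2, rt
Reagents that add atoms: none
Why: DMAP-catalysed acylation of the secondary alcohol installs the myristate, which from here on also serves as the protecting group of the C3 oxygen.

Step 15
Reactants: 23 (1R,5R)-3,3,5-trimethyl-4-oxocyclohexyl tetradecanoate
Product: 24 (1R)-3,5,5-trimethyl-4-[(trifluoromethanesulfonyl)oxy]cyclohex-3-en-1-yl tetradecanoate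
Conditions: Tf2O, 2,6-di-tert-butyl-4-methylpyridine, CH2Cl2, 0 °C → rt
Reagents that add atoms: trifluoromethanesulfonic anhydride, O=S(=O)(OS(=O)(=O)C(F)(F)F)C(F)(F)F
Why: Enol triflate formation with Tf2O and a hindered non-nucleophilic pyridine base: the ketone can enolise only towards the methyl-bearing carbon, so a single tetrasubstituted triflate forms, the ester is inert, the methyl-bearing centre (it only served to direct step 13) is erased and the remote carbinol centre is untouched.

Step 16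
Reactants: 25 (2E)-3-methylpent-2-en-4-yn-1-ol
Product: 26 (2E,4E)-3-methyl-5-(tributylstannyl)penta-2,4-dien-1-ol
Conditions: Bu3SnH, PdCl2(PPh3)2 (2 mol%), THF, 0 °C → rt; silica chromatography
Reagents that add atoms: tributyltin hydride, CCCC[SnH](CCCC)CCCC
Why: Palladium-catalysed hydrostannylation adds Sn–H syn across the terminal alkyne with tin on the unhindered terminal carbon, giving the 4E dienylstannane with the 2E alkene retained (the minor internal regioisomer is removed on silica).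

Step 17
Reactants: 24 (1R)-3,5,5-trimethyl-4-[(trifluoromethanesulfonyl)oxy]cyclohex-3-en-1-yl tetradecanoate; 26 (2E,4E)-3-methyl-5-(tributylstannyl)penta-2,4-dien-1-ol
Product: 27 (1R)-4-[(1E,3E)-5-hydroxy-3-methylpenta-1,3-dien-1-yl]-3,5,5-trimethylcyclohex-3-en-1-yl tetradecanoate
Conditions: Pd2(dba)3 (2.5 mol%), AsPh3 (20 mol%), NMP, 50 °C
Reagents that add atoms: none
Why: Stille cross-coupling: oxidative addition of zerovalent palladium into the enol triflate, AsPh3-accelerated transmetalation at the hindered centre and reductive elimination join C6 to C7 with retention of both alkene geometries under neutral conditions that spare the ester and the free alcohol.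

Step 18
Reactants: 27 (1R)-4-[(1E,3E)-5-hydroxy-3-methylpenta-1,3-dien-1-yl]-3,5,5-trimethylcyclohex-3-en-1-yl tetradecanoate
Product: 28 [(2E,4E)-3-methyl-5-[(4R)-2,6,6-trimethyl-4-(tetradecanoyloxy)cyclohex-1-en-1-yl]penta-2,4-dien-1-yl]triphenylphosphonium bromide
Conditions: PPh3·HBr, CH2Cl2, 0 °C → rt; precipitate from EtOAc
Reagents that add atoms: triphenylphosphine hydrobromide, [Br-].c1ccc(cc1)[PH+](c1ccccc1)c1ccccc1
Why: Acid-mediated allylic substitution: protonation and loss of water give a pentadienyl cation that PPh3 captures at the unhindered terminal carbon (SN1-type), yielding the crystalline E allylic phosphonium salt while the non-allylic ring ester is inert.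

Step 19
Reactants: 28 [(2E,4E)-3-methyl-5-[(4R)-2,6,6-trimethyl-4-(tetradecanoyloxy)cyclohex-1-en-1-yl]penta-2,4-dien-1-yl]triphenylphosphonium bromide; 29 (2E,4E,6E)-2,7-dimethylocta-2,4,6-trienedial (3 equiv)
Product: 31 (1R)-3,5,5-trimethyl-4-[(1E,3E,5E,7E,9E,11E)-3,7,12-trimethyl-13-oxotrideca-1,3,5,7,9,11-hexaen-1-yl]cyclohex-3-en-1-yl tetradecanoate, via phosphorus ylide 30 (not isolated)
Conditions: 1,2-epoxybutane, EtOH, reflux, dark; then heptane, reflux; excess 29 recovered on silica
Reagents that add atoms: none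
Why: Wittig olefination under base-free conditions in which bromide opens the epoxide and the resulting alkoxide generates ylide 30, so the ester is not cleaved; the excess of dialdehyde and the lower electrophilicity of the vinylogous product aldehyde restrict reaction to one end, and heating equilibrates the new disubstituted bond to E.

Step 20
Reactants: 31 (1R)-3,5,5-trimethyl-4-[(1E,3E,5E,7E,9E,11E)-3,7,12-trimethyl-13-oxotrideca-1,3,5,7,9,11-hexaen-1-yl]cyclohex-3-en-1-yl tetradecanoate
Product: 32 (1R)-4-[(1E,3E,5E,7E,9E,11E)-13-hydroxy-3,7,12-trimethyltrideca-1,3,5,7,9,11-hexaen-1-yl]-3,5,5-trimethylcyclohex-3-en-1-yl tetradecanoate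
Conditions: NaBH4, THF–EtOH, 0 °C
Reagents that add atoms: none
Why: NaBH4 reduces the polyenal chemoselectively by 1,2-addition to the allylic alcohol and does not touch the fatty ester.

Step 21
Reactants: 32 (1R)-4-[(1E,3E,5E,7E,9E,11E)-13-hydroxy-3,7,12-trimethyltrideca-1,3,5,7,9,11-hexaen-1-yl]-3,5,5-trimethylcyclohex-3-en-1-yl tetradecanoate
Product: 33 [(2E,4E,6E,8E,10E,12E)-2,7,11-trimethyl-13-[(4R)-2,6,6-trimethyl-4-(tetradecanoyloxy)cyclohex-1-en-1-yl]trideca-2,4,6,8,10,12-hexaen-1-yl]triphenylphosphonium bromide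
Conditions: PPh3·HBr, CH2Cl2, 0 °C → rt, dark
Reagents that add atoms: triphenylphosphine hydrobromide, [Br-].c1ccc(cc1)[PH+](c1ccccc1)c1ccccc1
Why: The same acid-mediated allylic substitution as in step 18, the polyenyl cation being trapped by PPh3 at the terminal carbon to give the E phosphonium salt.

Step 22
Reactants: 33 [(2E,4E,6E,8E,10E,12E)-2,7,11-trimethyl-13-[(4R)-2,6,6-trimethyl-4-(tetradecanoyloxy)cyclohex-1-en-1-yl]trideca-2,4,6,8,10,12-hexaen-1-yl]triphenylphosphonium bromide; 18 (1R,4R)-3,5,5-trimethyl-4-[(1E,3E)-3-methyl-5-oxopenta-1,3-dien-1-yl]cyclohex-2-en-1-yl hexadecanoate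
Product: 35 (3R,3'R,6'R)-3-(tetradecanoyloxy)-β,ε-caroten-3'-yl hexadecanoate (all-E; the target), via phosphorus ylide 34 (not isolated)
Conditions: 1,2-epoxybutane, EtOH–CH2Cl2, 60 °C, dark, Ar; then heptane, reflux; crystallise
Reagents that add atoms: none
Why: Wittig olefination of ylide 34 with the ε-ring dienal under the same neutral epoxide conditions forms the C11'=C12' bond without cleaving either fatty ester or ionising the allylic ester, no stereocentre is involved, and thermal equilibration gives the all-E polyene.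

**Compound list**

1 | mesityl oxide (4-methylpent-3-en-2-one) | CC(=O)C=C(C)C | starting material
2 | ethyl acetoacetate | CCOC(=O)CC(C)=O | starting material
3 | Michael adduct: ethyl 2-acetyl-3,3-dimethyl-5-oxohexanoate | CCOC(=O)C(C(C)=O)C(C)(C)CC(C)=O | intermediate
4 | ketol: ethyl 2-hydroxy-2,6,6-trimethyl-4-oxocyclohexane-1-carboxylate | CCOC(=O)C1C(C)(O)CC(=O)CC1(C)C | intermediate
5 | ethyl 2,6,6-trimethyl-4-oxocyclohex-2-ene-1-carboxylate (racemic) | CCOC(=O)C1C(C)=CC(=O)CC1(C)C | intermediate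
6 | ethyl (1RS,4RS)-4-hydroxy-2,6,6-trimethylcyclohex-2-ene-1-carboxylate (racemic trans) | O[C@H]1C=C(C)[C@H](C(=O)OCC)C(C)(C)C1.O[C@@H]1C=C(C)[C@@H](C(=O)OCC)C(C)(C)C1 | intermediate
7 | ethyl (1R,4R)-4-hydroxy-2,6,6-trimethylcyclohex-2-ene-1-carboxylate | O[C@H]1C=C(C)[C@H](C(=O)OCC)C(C)(C)C1 | intermediate
8 | ethyl (1R,4R)-4-[(tert-butyldimethylsilyl)oxy]-2,6,6-trimethylcyclohex-2-ene-1-carboxylate | CC(C)(C)[Si](C)(C)O[C@H]1C=C(C)[C@H](C(=O)OCC)C(C)(C)C1 | intermediate
9 | [(1R,4R)-4-[(tert-butyldimethylsilyl)oxy]-2,6,6-trimethylcyclohex-2-en-1-yl]methanol | CC(C)(C)[Si](C)(C)O[C@H]1C=C(C)[C@H](CO)C(C)(C)C1 | intermediate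
10 | (1R,4R)-4-[(tert-butyldimethylsilyl)oxy]-2,6,6-trimethylcyclohex-2-ene-1-carbaldehyde | CC(C)(C)[Si](C)(C)O[C@H]1C=C(C)[C@H](C=O)C(C)(C)C1 | intermediate
11 | triethyl (2E)-3-methyl-4-phosphonobut-2-enoate | CCOC(=O)/C=C(C)/CP(=O)(OCC)OCC | starting material
12 | lithiated phosphonate (lithium salt of the P-bearing carbanion of 11) | [Li+].CCOC(=O)/C=C(C)/[CH-]P(=O)(OCC)OCC | intermediate
13 | ethyl (2E,4E)-5-[(1R,4R)-4-[(tert-butyldimethylsilyl)oxy]-2,6,6-trimethylcyclohex-2-en-1-yl]-3-methylpenta-2,4-dienoate | CC(C)(C)[Si](C)(C)O[C@H]1C=C(C)[C@H](/C=C/C(C)=C/C(=O)OCC)C(C)(C)C1 | intermediate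
14 | (2E,4E)-5-[(1R,4R)-4-[(tert-butyldimethylsilyl)oxy]-2,6,6-trimethylcyclohex-2-en-1-yl]-3-methylpenta-2,4-dien-1-ol | CC(C)(C)[Si](C)(C)O[C@H]1C=C(C)[C@H](/C=C/C(C)=C/CO)C(C)(C)C1 | intermediate
15 | (2E,4E)-5-[(1R,4R)-4-[(tert-butyldimethylsilyl)oxy]-2,6,6-trimethylcyclohex-2-en-1-yl]-3-methylpenta-2,4-dienal | CC(C)(C)[Si](C)(C)O[C@H]1C=C(C)[C@H](/C=C/C(C)=C/C=O)C(C)(C)C1 | intermediate
16 | (2E,4E)-5-[(1R,4R)-4-hydroxy-2,6,6-trimethylcyclohex-2-en-1-yl]-3-methylpenta-2,4-dienal | O[C@H]1C=C(C)[C@H](/C=C/C(C)=C/C=O)C(C)(C)C1 | intermediate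
17 | palmitoyl chloride (hexadecanoyl chloride) | CCCCCCCCCCCCCCCC(=O)Cl | starting material
18 | (1R,4R)-3,5,5-trimethyl-4-[(1E,3E)-3-methyl-5-oxopenta-1,3-dien-1-yl]cyclohex-2-en-1-yl hexadecanoate | CCCCCCCCCCCCCCCC(=O)O[C@H]1C=C(C)[C@H](/C=C/C(C)=C/C=O)C(C)(C)C1 | intermediate
19 | ketoisophorone (2,6,6-trimethylcyclohex-2-ene-1,4-dione) | CC1=CC(=O)CC(C)(C)C1=O | starting material
20 | (6R)-2,2,6-trimethylcyclohexane-1,4-dione | O=C1[C@H](C)CC(=O)CC1(C)C | intermediate
21 | (4R,6R)-4-hydroxy-2,2,6-trimethylcyclohexan-1-one | O=C1[C@H](C)C[C@@H](O)CC1(C)C | intermediate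
22 | myristoyl chloride (tetradecanoyl chloride) | CCCCCCCCCCCCCC(=O)Cl | starting material
23 | (1R,5R)-3,3,5-trimethyl-4-oxocyclohexyl tetradecanoate | O=C1[C@H](C)C[C@@H](OC(=O)CCCCCCCCCCCCC)CC1(C)C | intermediate
24 | (1R)-3,5,5-trimethyl-4-[(trifluoromethanesulfonyl)oxy]cyclohex-3-en-1-yl tetradecanoate | FC(F)(F)S(=O)(=O)OC1=C(C)C[C@@H](OC(=O)CCCCCCCCCCCCC)CC1(C)C | intermediate
25 | (2E)-3-methylpent-2-en-4-yn-1-ol | C#C/C(C)=C/CO | starting material
26 | (2E,4E)-3-methyl-5-(tributylstannyl)penta-2,4-dien-1-ol | CCCC[Sn](CCCC)(CCCC)/C=C/C(C)=C/CO | intermediate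
27 | (1R)-4-[(1E,3E)-5-hydroxy-3-methylpenta-1,3-dien-1-yl]-3,5,5-trimethylcyclohex-3-en-1-yl tetradecanoate | OC/C=C(C)/C=C/C1=C(C)C[C@@H](OC(=O)CCCCCCCCCCCCC)CC1(C)C | intermediate
28 | [(2E,4E)-3-methyl-5-[(4R)-2,6,6-trimethyl-4-(tetradecanoyloxy)cyclohex-1-en-1-yl]penta-2,4-dien-1-yl]triphenylphosphonium bromide | [Br-].c1ccc(cc1)[P+](c1ccccc1)(c1ccccc1)C/C=C(C)/C=C/C1=C(C)C[C@@H](OC(=O)CCCCCCCCCCCCC)CC1(C)C | intermediate
29 | (2E,4E,6E)-2,7-dimethylocta-2,4,6-trienedial (C10 dialdehyde) | O=C/C(C)=C/C=C/C=C(C)/C=O | starting material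
30 | phosphorus ylide of 28 (triphenylphosphoranylidene at C1 of the pentadienyl chain) | c1ccc(cc1)P(c1ccccc1)(c1ccccc1)=C/C=C(C)/C=C/C1=C(C)C[C@@H](OC(=O)CCCCCCCCCCCCC)CC1(C)C | intermediate
31 | (1R)-3,5,5-trimethyl-4-[(1E,3E,5E,7E,9E,11E)-3,7,12-trimethyl-13-oxotrideca-1,3,5,7,9,11-hexaen-1-yl]cyclohex-3-en-1-yl tetradecanoate (C25 aldehyde) | O=C/C(C)=C/C=C/C=C(C)/C=C/C=C(C)/C=C/C1=C(C)C[C@@H](OC(=O)CCCCCCCCCCCCC)CC1(C)C | intermediate
32 | (1R)-4-[(1E,3E,5E,7E,9E,11E)-13-hydroxy-3,7,12-trimethyltrideca-1,3,5,7,9,11-hexaen-1-yl]-3,5,5-trimethylcyclohex-3-en-1-yl tetradecanoate (C25 alcohol) | OC/C(C)=C/C=C/C=C(C)/C=C/C=C(C)/C=C/C1=C(C)C[C@@H](OC(=O)CCCCCCCCCCCCC)CC1(C)C | intermediate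
33 | [(2E,4E,6E,8E,10E,12E)-2,7,11-trimethyl-13-[(4R)-2,6,6-trimethyl-4-(tetradecanoyloxy)cyclohex-1-en-1-yl]trideca-2,4,6,8,10,12-hexaen-1-yl]triphenylphosphonium bromide | [Br-].c1ccc(cc1)[P+](c1ccccc1)(c1ccccc1)C/C(C)=C/C=C/C=C(C)/C=C/C=C(C)/C=C/C1=C(C)C[C@@H](OC(=O)CCCCCCCCCCCCC)CC1(C)C | intermediate
34 | phosphorus ylide of 33 (triphenylphosphoranylidene at C1 of the tridecahexaenyl chain) | c1ccc(cc1)P(c1ccccc1)(c1ccccc1)=C/C(C)=C/C=C/C=C(C)/C=C/C=C(C)/C=C/C1=C(C)C[C@@H](OC(=O)CCCCCCCCCCCCC)CC1(C)C | intermediate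
35 | (3R,3'R,6'R)-3-(tetradecanoyloxy)-β,ε-caroten-3'-yl hexadecanoate (lutein 3-myristate 3'-palmitate, all-E) | CCCCCCCCCCCCCCCC(=O)O[C@H]1C=C(C)[C@H](/C=C/C(C)=C/C=C/C(C)=C/C=C/C=C(C)/C=C/C=C(C)/C=C/C2=C(C)C[C@@H](OC(=O)CCCCCCCCCCCCC)CC2(C)C)C(C)(C)C1 | target

**Step count and risks**

Total step count: 22. Longest linear sequence: 12 steps (steps 1–11, then 22). The β-ring/C25 arm is 10 steps (12–15, 17–22) and the stannane arm is one step (16).

The three steps most likely to fail:

Step 2 (the hydride may favour the cis alcohol, leaving little trans material). The fallback sets out from 5 and comes back at 6. The same reduction is run and the cis alcohol, racemic ethyl (1RS,4SR)-4-hydroxy-2,6,6-trimethylcyclohex-2-ene-1-carboxylate F1, is collected. A Mitsunobu reaction (4-nitrobenzoic acid, PPh3, DIAD, THF, 0 °C) inverts the carbinol carbon by SN2 displacement to the trans ester, racemic ethyl (1RS,4RS)-2,6,6-trimethyl-4-[(4-nitrobenzoyl)oxy]cyclohex-2-ene-1-carboxylate F2. K2CO3 in EtOH at rt removes the aryl ester and gives 6.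

Step 3 (the lipase may show low selectivity or the opposite sense on this substrate). The fallback sets out from 6 and comes back at 7, replacing enzymatic by classical resolution. Racemic 6 is esterified with (2S)-2-methoxy-2-phenylacetic acid (DCC, DMAP, CH2Cl2) to give two diastereomers: ethyl (1R,4R)-4-{[(2S)-2-methoxy-2-phenylacetyl]oxy}-2,6,6-trimethylcyclohex-2-ene-1-carboxylate F3 and ethyl (1S,4S)-4-{[(2S)-2-methoxy-2-phenylacetyl]oxy}-2,6,6-trimethylcyclohex-2-ene-1-carboxylate F4. They are separated on silica or by crystallisation and assigned by the mandelate NMR shift model. K2CO3 in EtOH then cleaves F3 to 7.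

Step 7 (the aldehyde 10 is hindered and may epimerise at C1 or isomerise into conjugation under the basic conditions). The fallback sets out from 9 and comes back at 13, reversing the polarity so that no enolisable aldehyde is used. Alcohol 9 is converted by Mitsunobu thioetherification (1-phenyl-1H-tetrazole-5-thiol, PPh3, DIAD, THF) into the sulfide 5-({[(1R,4R)-4-[(tert-butyldimethylsilyl)oxy]-2,6,6-trimethylcyclohex-2-en-1-yl]methyl}sulfanyl)-1-phenyl-1H-tetrazole F5. Oxidation with H2O2 and (NH4)6Mo7O24 in EtOH gives the sulfone 5-({[(1R,4R)-4-[(tert-butyldimethylsilyl)oxy]-2,6,6-trimethylcyclohex-2-en-1-yl]methyl}sulfonyl)-1-phenyl-1H-tetrazole F6. Julia–Kocienski olefination of F6 (KN(SiMe3)2, THF, −78 °C) with commercial ethyl (2E)-3-methyl-4-oxobut-2-enoate forms the E C7'=C8' bond and gives 13.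

**Further compounds**

F1 | step 2 | ethyl (1RS,4SR)-4-hydroxy-2,6,6-trimethylcyclohex-2-ene-1-carboxylate (racemic cis) | O[C@@H]1C=C(C)[C@H](C(=O)OCC)C(C)(C)C1.O[C@H]1C=C(C)[C@@H](C(=O)OCC)C(C)(C)C1
F2 | step 2 | ethyl (1RS,4RS)-2,6,6-trimethyl-4-[(4-nitrobenzoyl)oxy]cyclohex-2-ene-1-carboxylate (racemic trans) | O=C(O[C@H]1C=C(C)[C@H](C(=O)OCC)C(C)(C)C1)c1ccc(cc1)[N+](=O)[O-].O=C(O[C@@H]1C=C(C)[C@@H](C(=O)OCC)C(C)(C)C1)c1ccc(cc1)[N+](=O)[O-]
F3 | step 3 | ethyl (1R,4R)-4-{[(2S)-2-methoxy-2-phenylacetyl]oxy}-2,6,6-trimethylcyclohex-2-ene-1-carboxylate | CO[C@H](C(=O)O[C@H]1C=C(C)[C@H](C(=O)OCC)C(C)(C)C1)c1ccccc1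
F4 | step 3 | ethyl (1S,4S)-4-{[(2S)-2-methoxy-2-phenylacetyl]oxy}-2,6,6-trimethylcyclohex-2-ene-1-carboxylate | CO[C@H](C(=O)O[C@@H]1C=C(C)[C@@H](C(=O)OCC)C(C)(C)C1)c1ccccc1
F5 | step 7 | 5-({[(1R,4R)-4-[(tert-butyldimethylsilyl)oxy]-2,6,6-trimethylcyclohex-2-en-1-yl]methyl}sulfanyl)-1-phenyl-1H-tetrazole | CC(C)(C)[Si](C)(C)O[C@H]1C=C(C)[C@H](CSc2nnnn2-c2ccccc2)C(C)(C)C1
F6 | step 7 | 5-({[(1R,4R)-4-[(tert-butyldimethylsilyl)oxy]-2,6,6-trimethylcyclohex-2-en-1-yl]methyl}sulfonyl)-1-phenyl-1H-tetrazole | CC(C)(C)[Si](C)(C)O[C@H]1C=C(C)[C@H](CS(=O)(=O)c2nnnn2-c2ccccc2)C(C)(C)C1
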